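The route builds ring A of the apigenin half last. That ring is a C5 phenol carrying the acacetin C3 at C6 and oxygen at C7, fused through C4a–C8a to a 4-pyranone; a Danheiser benzannulation delivers exactly this array. In one operation, Wolff rearrangement, ketene–ynol ether [2+2] cycloaddition, four-electron ring opening and six-electron ring closure should form C8a–C8, C7–C8, C5–C6 and C4a–C5, close ring A and fix the hindered C3–C6 biaryl bond regiospecifically. The precursors are a 6-aryl-2-(diazoacetyl)-4-pyranone and benzyl-protected acacetin bearing a triisopropylsiloxyethynyl group at C3; desilylation and hydrogenolysis then finish the synthesis.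

Key step: step 9

Remark: the target has no stereocentre and its SMILES leaves the C3–C6 biaryl axis unassigned, so no stereocontrol is planned. In the key step the locants C4a to C8a refer to the apigenin unit.

Step 1
Reactants: 1 acacetin (5,7-dihydroxy-2-(4-methoxyphenyl)-4H-chromen-4-one)
Product: 2 5,7-bis(benzyloxy)-2-(4-methoxyphenyl)-4H-chromen-4-one
Conditions: BnBr, K2CO3, DMF, 80 °C
Reagents that add atoms: benzyl bromide, BrCc1ccccc1
Why: Williamson ether synthesis, in which DMF and heat also alkylate the hydrogen-bonded 5-OH while the aryl methyl ether is untouched.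

Step 2
Reactants: 2 5,7-bis(benzyloxy)-2-(4-methoxyphenyl)-4H-chromen-4-one
Product: 4 5,7-bis(benzyloxy)-3-iodo-2-(4-methoxyphenyl)-4H-chromen-4-one, via 3-lithioflavone 3 (not isolated)
Conditions: LiN(iPr)2, THF, −78 °C; then I2, −78 °C to rt
Reagents that add atoms: iodine, II
Why: Carbonyl-directed C3 lithiation of the flavone followed by iodine quench is the established entry to 3-iodo-5,7-dialkoxyflavones, whereas electrophilic iodination would attack the electron-rich ring A.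

Step 3
Reactants: 4 5,7-bis(benzyloxy)-3-iodo-2-(4-methoxyphenyl)-4H-chromen-4-one
Product: 6 5,7-bis(benzyloxy)-3-ethynyl-2-(4-methoxyphenyl)-4H-chromen-4-one, via trimethylsilylalkyne 5 (not isolated)
Conditions: HC≡CSiMe3, PdCl2(PPh3)2, CuI, Et3N, DMF, 50 °C; then K2CO3 (cat.), MeOH, rt
Reagents that add atoms: ethynyltrimethylsilane, C#C[Si](C)(C)C
Why: Sonogashira coupling of the 3-iodoflavone followed by methanolysis of the C–Si bond in the same flask should give the terminal alkyne, the 2-aryl group shielding C2 from conjugate addition of methoxide.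

Step 4
Reactants: 6 5,7-bis(benzyloxy)-3-ethynyl-2-(4-methoxyphenyl)-4H-chromen-4-one
Product: 9 5,7-bis(benzyloxy)-2-(4-methoxyphenyl)-3-{[tri(propan-2-yl)silyloxy]ethynyl}-4H-chromen-4-one, via lithium acetylide 7 (not isolated), via lithium ynolate 8 (not isolated)
Conditions: LiN(SiMe3)2, THF, −78 °C; t-BuOOLi (from t-BuOOH, LiN(SiMe3)2), −78 to 0 °C; TIPSOTf, −78 °C to rt
Reagents that add atoms: tert-butyl hydroperoxide, CC(C)(C)OO; triisopropylsilyl trifluoromethanesulfonate, CC(C)[Si](C(C)C)(C(C)C)OS(=O)(=O)C(F)(F)F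
Why: Electrophilic oxygen transfer from lithium tert-butyl peroxide to a lithium acetylide (Julia-type acetylide oxidation) gives the ynolate, which the bulky silyl triflate should trap on oxygen; the non-nucleophilic amide base spares the chromone.

Step 5
Reactants: 10 4'-(benzyloxy)acetophenone
Product: 11 1-[4-(benzyloxy)phenyl]butane-1,3-dione
Conditions: NaH, EtOAc, THF, 65 °C; aq. HCl work-up
Reagents that add atoms: ethyl acetate, CCOC(C)=O
Why: Crossed Claisen condensation of the ketone enolate with ethyl acetate, driven to completion by formation of the stable diketonate.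

Step 6
Reactants: 11 1-[4-(benzyloxy)phenyl]butane-1,3-dione; 12 diethyl oxalate
Product: 14 ethyl 6-[4-(benzyloxy)phenyl]-4-oxo-4H-pyran-2-carboxylate, via triketo ester 13 (not isolated)
Conditions: NaOEt, EtOH, 0 to 50 °C; then HCl (4 M in dioxane), EtOH, 60 °C
Reagents that add atoms: none
Why: A second Claisen condensation under equilibrating conditions acylates the terminal methyl group, and acid-catalysed cyclodehydration of the 1,3,5-tricarbonyl chain closes the 4-pyranone, anhydrous acid sparing the ester and the benzyl ether.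

Step 7
Reactants: 14 ethyl 6-[4-(benzyloxy)phenyl]-4-oxo-4H-pyran-2-carboxylate
Product: 15 6-[4-(benzyloxy)phenyl]-4-oxo-4H-pyran-2-carboxylic acid
Conditions: LiOH, THF/H2O, 0 °C; then 1 M HCl
Reagents that add atoms: lithium hydroxide, [Li+].[OH-]
Why: Saponification of an activated ester at low temperature, with the acid quench reclosing any ring-opened triketone form to the pyranone.

Step 8
Reactants: 15 6-[4-(benzyloxy)phenyl]-4-oxo-4H-pyran-2-carboxylic acid
Product: 17 2-[4-(benzyloxy)phenyl]-6-(2-diazoacetyl)-4H-pyran-4-one, via acid chloride 16 (not isolated)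
Conditions: (COCl)2, DMF (cat.), CH2Cl2, 0 °C to rt; then CH2N2, Et2O/CH2Cl2, 0 °C
Reagents that add atoms: diazomethane, C=[N+]=[N-]
Why: Acid chloride formation and C-acylation of diazomethane (the first stage of an Arndt–Eistert sequence), a second equivalent of diazomethane removing the HCl.

Step 9
Reactants: 17 2-[4-(benzyloxy)phenyl]-6-(2-diazoacetyl)-4H-pyran-4-one; 9 5,7-bis(benzyloxy)-2-(4-methoxyphenyl)-3-{[tri(propan-2-yl)silyloxy]ethynyl}-4H-chromen-4-one
Product: 22 3-{2-[4-(benzyloxy)phenyl]-5-hydroxy-4-oxo-7-[tri(propan-2-yl)silyloxy]-4H-chromen-6-yl}-5,7-bis(benzyloxy)-2-(4-methoxyphenyl)-4H-chromen-4-one, via pyranonylketene 18 (not isolated), via cyclobutenone 19 (not isolated), via dienylketene 20 (not isolated), via cyclohexadienone 21 (not isolated)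
Conditions: hν (440 nm LEDs), ClCH2CH2Cl, rt, slow addition of 17; then 80 °C
Reagents that add atoms: none
Why: Light at 440 nm should be absorbed only by the diazoketone, so N2 is lost and Wolff rearrangement (shift of the pyranonyl carbon, C8a–C8) gives ketene 18, whose carbonyl carbon is attacked by the oxygen-remote, nucleophilic carbon of siloxyalkyne 9 in a [2+2] cycloaddition (C5–C6 and C7–C8) to cyclobutenone 19. On warming, 19 opens reversibly by conrotatory four-electron electrocyclic cleavage to dienylketene 20, and ring A closes by thermal disrotatory six-electron electrocyclisation between the ketene carbon and pyranone C5 (C4a–C5) to dienone 21, which enolises at its doubly activated C4a–H to the chelated C5 phenol. The closest known chemistry is the second-generation Danheiser benzannulation of alkenyl and heteroaryl diazomethyl ketones with siloxyalkynes, here with the enol-ether-like, weakly aromatic C5=C6 bond of a 4-pyranone as the participating π bond. No stereocentre is created, since the single centres of 19 and 21 are lost on aromatisation. The step needs one orientation of the ketene–alkyne union, and the siloxy oxygen secures it by polarising the alkyne so that the flavone-bearing carbon bonds to the ketene carbonyl, which places the acacetin unit at C6 between the two oxygens and excludes the C8 isomer. Slow addition of 17 keeps the ketene concentration low against dimerisation, and the hydrogen-bonded C5–OH of 22 is a poor acceptor for surplus ketene.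

Step 10
Reactants: 22 3-{2-[4-(benzyloxy)phenyl]-5-hydroxy-4-oxo-7-[tri(propan-2-yl)silyloxy]-4H-chromen-6-yl}-5,7-bis(benzyloxy)-2-(4-methoxyphenyl)-4H-chromen-4-one
Product: 23 3-{2-[4-(benzyloxy)phenyl]-5,7-dihydroxy-4-oxo-4H-chromen-6-yl}-5,7-bis(benzyloxy)-2-(4-methoxyphenyl)-4H-chromen-4-one
Conditions: Bu4NF, AcOH, THF, 0 °C
Reagents that add atoms: none
Why: Fluoride-induced cleavage of an aryl silyl ether, with acetic acid buffering the phenoxide and leaving the benzyl and methyl ethers untouched.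

Step 11
Reactants: 23 3-{2-[4-(benzyloxy)phenyl]-5,7-dihydroxy-4-oxo-4H-chromen-6-yl}-5,7-bis(benzyloxy)-2-(4-methoxyphenyl)-4H-chromen-4-one
Product: 24 3-[5,7-dihydroxy-2-(4-hydroxyphenyl)-4-oxo-4H-chromen-6-yl]-5,7-dihydroxy-2-(4-methoxyphenyl)-4H-chromen-4-one (target)
Conditions: H2 (1 atm), 10% Pd/C, THF/MeOH, rt
Reagents that add atoms: none
Why: Catalytic hydrogenolysis of the three benzyl aryl ethers, to which the methyl ether and both chromone rings should be inert at atmospheric pressure.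

Compound list
1 | acacetin, 5,7-dihydroxy-2-(4-methoxyphenyl)-4H-chromen-4-one | COc1ccc(cc1)-c1cc(=O)c2c(O)cc(O)cc2o1 | starting material
2 | 5,7-bis(benzyloxy)-2-(4-methoxyphenyl)-4H-chromen-4-one | COc1ccc(cc1)-c1cc(=O)c2c(OCc3ccccc3)cc(OCc3ccccc3)cc2o1 | intermediate
3 | [5,7-bis(benzyloxy)-2-(4-methoxyphenyl)-4-oxo-4H-chromen-3-yl]lithium (not isolated) | COc1ccc(cc1)-c1oc2cc(OCc3ccccc3)cc(OCc3ccccc3)c2c(=O)c1[Li] | intermediate
4 | 5,7-bis(benzyloxy)-3-iodo-2-(4-methoxyphenyl)-4H-chromen-4-one | COc1ccc(cc1)-c1oc2cc(OCc3ccccc3)cc(OCc3ccccc3)c2c(=O)c1I | intermediate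
5 | 5,7-bis(benzyloxy)-2-(4-methoxyphenyl)-3-[(trimethylsilyl)ethynyl]-4H-chromen-4-one (not isolated) | COc1ccc(cc1)-c1oc2cc(OCc3ccccc3)cc(OCc3ccccc3)c2c(=O)c1C#C[Si](C)(C)C | intermediate
6 | 5,7-bis(benzyloxy)-3-ethynyl-2-(4-methoxyphenyl)-4H-chromen-4-one | COc1ccc(cc1)-c1oc2cc(OCc3ccccc3)cc(OCc3ccccc3)c2c(=O)c1C#C | intermediate
7 | lithium acetylide of 6 (not isolated) | COc1ccc(cc1)-c1oc2cc(OCc3ccccc3)cc(OCc3ccccc3)c2c(=O)c1C#C[Li] | intermediate
8 | lithium 2-[5,7-bis(benzyloxy)-2-(4-methoxyphenyl)-4-oxo-4H-chromen-3-yl]ethynolate (not isolated) | COc1ccc(cc1)-c1oc2cc(OCc3ccccc3)cc(OCc3ccccc3)c2c(=O)c1C#CO[Li] | intermediate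
9 | 5,7-bis(benzyloxy)-2-(4-methoxyphenyl)-3-{[tri(propan-2-yl)silyloxy]ethynyl}-4H-chromen-4-one | COc1ccc(cc1)-c1oc2cc(OCc3ccccc3)cc(OCc3ccccc3)c2c(=O)c1C#CO[Si](C(C)C)(C(C)C)C(C)C | intermediate
10 | 4'-(benzyloxy)acetophenone | CC(=O)c1ccc(OCc2ccccc2)cc1 | starting material
11 | 1-[4-(benzyloxy)phenyl]butane-1,3-dione | CC(=O)CC(=O)c1ccc(OCc2ccccc2)cc1 | intermediate
12 | diethyl oxalate | CCOC(=O)C(=O)OCC | starting material
13 | ethyl 6-[4-(benzyloxy)phenyl]-2,4,6-trioxohexanoate (not isolated) | CCOC(=O)C(=O)CC(=O)CC(=O)c1ccc(OCc2ccccc2)cc1 | intermediate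
14 | ethyl 6-[4-(benzyloxy)phenyl]-4-oxo-4H-pyran-2-carboxylate | CCOC(=O)c1cc(=O)cc(-c2ccc(OCc3ccccc3)cc2)o1 | intermediate
15 | 6-[4-(benzyloxy)phenyl]-4-oxo-4H-pyran-2-carboxylic acid | OC(=O)c1cc(=O)cc(-c2ccc(OCc3ccccc3)cc2)o1 | intermediate
16 | 6-[4-(benzyloxy)phenyl]-4-oxo-4H-pyran-2-carbonyl chloride (not isolated) | ClC(=O)c1cc(=O)cc(-c2ccc(OCc3ccccc3)cc2)o1 | intermediate
17 | 2-[4-(benzyloxy)phenyl]-6-(2-diazoacetyl)-4H-pyran-4-one | [N-]=[N+]=CC(=O)c1cc(=O)cc(-c2ccc(OCc3ccccc3)cc2)o1 | intermediate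
18 | 2-[4-(benzyloxy)phenyl]-6-(2-oxoethenyl)-4H-pyran-4-one, the pyranonylketene (not isolated) | O=C=Cc1cc(=O)cc(-c2ccc(OCc3ccccc3)cc2)o1 | intermediate
19 | 4-{6-[4-(benzyloxy)phenyl]-4-oxo-4H-pyran-2-yl}-2-[5,7-bis(benzyloxy)-2-(4-methoxyphenyl)-4-oxo-4H-chromen-3-yl]-3-[tri(propan-2-yl)silyloxy]cyclobut-2-en-1-one (racemic, not isolated) | O=C1C(c2cc(=O)cc(-c3ccc(OCc4ccccc4)cc3)o2)C(O[Si](C(C)C)(C(C)C)C(C)C)=C1c1c(-c2ccc(OC)cc2)oc2cc(OCc3ccccc3)cc(OCc3ccccc3)c2c1=O | intermediate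
20 | (3E)-2-[5,7-bis(benzyloxy)-2-(4-methoxyphenyl)-4-oxo-4H-chromen-3-yl]-4-{6-[4-(benzyloxy)phenyl]-4-oxo-4H-pyran-2-yl}-3-[tri(propan-2-yl)silyloxy]buta-1,3-dien-1-one, pyranonyl group cis to the ketene-bearing carbon (not isolated) | O=C=C(c1c(-c2ccc(OC)cc2)oc2cc(OCc3ccccc3)cc(OCc3ccccc3)c2c1=O)/C(O[Si](C(C)C)(C(C)C)C(C)C)=C\c1cc(=O)cc(-c2ccc(OCc3ccccc3)cc2)o1 | intermediate
21 | 2-[4-(benzyloxy)phenyl]-6-[5,7-bis(benzyloxy)-2-(4-methoxyphenyl)-4-oxo-4H-chromen-3-yl]-7-[tri(propan-2-yl)silyloxy]-4aH-chromene-4,5-dione (racemic, not isolated) | O=C1C(c3c(-c4ccc(OC)cc4)oc4cc(OCc5ccccc5)cc(OCc5ccccc5)c4c3=O)=C(O[Si](C(C)C)(C(C)C)C(C)C)C=C2OC(-c3ccc(OCc4ccccc4)cc3)=CC(=O)C12 | intermediate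
22 | 3-{2-[4-(benzyloxy)phenyl]-5-hydroxy-4-oxo-7-[tri(propan-2-yl)silyloxy]-4H-chromen-6-yl}-5,7-bis(benzyloxy)-2-(4-methoxyphenyl)-4H-chromen-4-one | COc1ccc(cc1)-c1oc2cc(OCc3ccccc3)cc(OCc3ccccc3)c2c(=O)c1-c1c(O[Si](C(C)C)(C(C)C)C(C)C)cc2oc(-c3ccc(OCc4ccccc4)cc3)cc(=O)c2c1O | intermediate
23 | 3-{2-[4-(benzyloxy)phenyl]-5,7-dihydroxy-4-oxo-4H-chromen-6-yl}-5,7-bis(benzyloxy)-2-(4-methoxyphenyl)-4H-chromen-4-one | COc1ccc(cc1)-c1oc2cc(OCc3ccccc3)cc(OCc3ccccc3)c2c(=O)c1-c1c(O)cc2oc(-c3ccc(OCc4ccccc4)cc3)cc(=O)c2c1O | intermediate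
24 | 3-[5,7-dihydroxy-2-(4-hydroxyphenyl)-4-oxo-4H-chromen-6-yl]-5,7-dihydroxy-2-(4-methoxyphenyl)-4H-chromen-4-one | COc1ccc(-c2oc3cc(O)cc(O)c3c(=O)c2-c2c(O)cc3oc(-c4ccc(O)cc4)cc(=O)c3c2O)cc1 | target

Total step count: 11. Longest linear sequence: 7 steps (steps 1–4 or steps 5–8, then steps 9–11).

Steps most likely to fail

Step 9. The diazoketone may be consumed without productive union. Possible causes are light absorption and photodegradation by the pyranone or flavone chromophores, dimerisation of the ketene before it meets the hindered alkyne, or reclosure of the dienylketene without electrocyclisation. The fallback sets out from iodide 4 and returns at target 24; it makes the apigenin half conventionally and joins the halves by cross-coupling. Commercial apigenin would be benzylated at O7 and O4' (BnBr, K2CO3, acetone, reflux) to 7-(benzyloxy)-2-[4-(benzyloxy)phenyl]-5-hydroxy-4H-chromen-4-one F1. Iodination ortho to the chelated phenol (BnMe3N·ICl2, CaCO3, CH2Cl2/MeOH) should give 7-(benzyloxy)-2-[4-(benzyloxy)phenyl]-5-hydroxy-6-iodo-4H-chromen-4-one F2, and benzylation of O5 (BnBr, K2CO3, DMF, 60 °C) gives 5,7-bis(benzyloxy)-2-[4-(benzyloxy)phenyl]-6-iodo-4H-chromen-4-one F3. Miyaura borylation (B2pin2, PdCl2(dppf), KOAc, dioxane, 90 °C) would give 5,7-bis(benzyloxy)-2-[4-(benzyloxy)phenyl]-6-(4,4,5,5-tetramethyl-1,3,2-dioxaborolan-2-yl)-4H-chromen-4-one F4. Suzuki–Miyaura coupling of F4 with 4 (Pd(OAc)2, SPhos, K3PO4, toluene/H2O, 100 °C) would give 3-{5,7-bis(benzyloxy)-2-[4-(benzyloxy)phenyl]-4-oxo-4H-chromen-6-yl}-5,7-bis(benzyloxy)-2-(4-methoxyphenyl)-4H-chromen-4-one F5, and hydrogenolysis of its five benzyl ethers (H2, Pd/C) gives 24.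

Step 4. Oxygen transfer to the electron-poor acetylide may be incomplete, the peroxide may attack the chromone, or the ynolate may be protonated or C-silylated instead of O-silylated. The fallback sets out from iodide 4 and returns at 9; it reaches the same ynolate by Kowalski ester homologation. Palladium-catalysed methoxycarbonylation (CO, MeOH, Pd(OAc)2, dppf, Et3N, DMF, 70 °C) would give methyl 5,7-bis(benzyloxy)-2-(4-methoxyphenyl)-4-oxo-4H-chromene-3-carboxylate F6. Addition of LiCHBr2 (CH2Br2, lithium 2,2,6,6-tetramethylpiperidide, THF, −78 °C) and enolisation with LiN(SiMe3)2 would give, as its lithium enolate in the flask, 5,7-bis(benzyloxy)-3-(2,2-dibromoacetyl)-2-(4-methoxyphenyl)-4H-chromen-4-one F7. Bromine–lithium exchange with n-BuLi and warming should trigger the carbenoid rearrangement to ynolate 8, which TIPSCl silylates on oxygen to 9.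

Step 2. The amide base may deprotonate a benzylic CH2 of the 5-O-benzyl group (followed by Wittig-type rearrangement or attack on the C4 carbonyl) in competition with C3 lithiation. The fallback sets out from 2 and returns at 5; it functionalises C3 by oxidation instead of metalation. Epoxidation of the C2=C3 bond with dimethyldioxirane (acetone/CH2Cl2, 0 °C) would give 5,7-bis(benzyloxy)-2,3-epoxy-2-(4-methoxyphenyl)-2,3-dihydro-4H-chromen-4-one F8, which TsOH (cat.) isomerises to the flavonol 5,7-bis(benzyloxy)-3-hydroxy-2-(4-methoxyphenyl)-4H-chromen-4-one F9. Triflation (Tf2O, pyridine, CH2Cl2, 0 °C) would give 5,7-bis(benzyloxy)-2-(4-methoxyphenyl)-4-oxo-4H-chromen-3-yl trifluoromethanesulfonate F10. Sonogashira coupling of F10 with ethynyltrimethylsilane (PdCl2(PPh3)2, CuI, Et3N, DMF) gives 5, which is desilylated to 6 as in step 3.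

Further compounds
F1 | step 9 | 7-(benzyloxy)-2-[4-(benzyloxy)phenyl]-5-hydroxy-4H-chromen-4-one | O=c1cc(-c2ccc(OCc3ccccc3)cc2)oc2cc(OCc3ccccc3)cc(O)c12
F2 | step 9 | 7-(benzyloxy)-2-[4-(benzyloxy)phenyl]-5-hydroxy-6-iodo-4H-chromen-4-one | O=c1cc(-c2ccc(OCc3ccccc3)cc2)oc2cc(OCc3ccccc3)c(I)c(O)c12
F3 | step 9 | 5,7-bis(benzyloxy)-2-[4-(benzyloxy)phenyl]-6-iodo-4H-chromen-4-one | O=c1cc(-c2ccc(OCc3ccccc3)cc2)oc2cc(OCc3ccccc3)c(I)c(OCc3ccccc3)c12
F4 | step 9 | 5,7-bis(benzyloxy)-2-[4-(benzyloxy)phenyl]-6-(4,4,5,5-tetramethyl-1,3,2-dioxaborolan-2-yl)-4H-chromen-4-one | O=c1cc(-c2ccc(OCc3ccccc3)cc2)oc2cc(OCc3ccccc3)c(B3OC(C)(C)C(C)(C)O3)c(OCc3ccccc3)c12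
F5 | step 9 | 3-{5,7-bis(benzyloxy)-2-[4-(benzyloxy)phenyl]-4-oxo-4H-chromen-6-yl}-5,7-bis(benzyloxy)-2-(4-methoxyphenyl)-4H-chromen-4-one | COc1ccc(cc1)-c1oc2cc(OCc3ccccc3)cc(OCc3ccccc3)c2c(=O)c1-c1c(OCc2ccccc2)cc2oc(-c3ccc(OCc4ccccc4)cc3)cc(=O)c2c1OCc1ccccc1
F6 | step 4 | methyl 5,7-bis(benzyloxy)-2-(4-methoxyphenyl)-4-oxo-4H-chromene-3-carboxylate | COC(=O)c1c(-c2ccc(OC)cc2)oc2cc(OCc3ccccc3)cc(OCc3ccccc3)c2c1=O
F7 | step 4 | 5,7-bis(benzyloxy)-3-(2,2-dibromoacetyl)-2-(4-methoxyphenyl)-4H-chromen-4-one (formed as its lithium enolate, not isolated) | O=C(C(Br)Br)c1c(-c2ccc(OC)cc2)oc2cc(OCc3ccccc3)cc(OCc3ccccc3)c2c1=O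
F8 | step 2 | 5,7-bis(benzyloxy)-2,3-epoxy-2-(4-methoxyphenyl)-2,3-dihydro-4H-chromen-4-one (racemic, cis ring fusion) | COc1ccc(cc1)C12OC1C(=O)c1c(OCc3ccccc3)cc(OCc3ccccc3)cc1O2
F9 | step 2 | 5,7-bis(benzyloxy)-3-hydroxy-2-(4-methoxyphenyl)-4H-chromen-4-one | COc1ccc(cc1)-c1oc2cc(OCc3ccccc3)cc(OCc3ccccc3)c2c(=O)c1O
F10 | step 2 | 5,7-bis(benzyloxy)-2-(4-methoxyphenyl)-4-oxo-4H-chromen-3-yl trifluoromethanesulfonate | COc1ccc(cc1)-c1oc2cc(OCc3ccccc3)cc(OCc3ccccc3)c2c(=O)c1OS(=O)(=O)C(F)(F)F
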